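**Plan**

1. Retrosynthetic cuts, in order: the C8–OOH bond with the C6=C7 shift (ene reaction on a Δ7 lactone); the δ-lactone bonds C15–C1 and O(3)–C16; the C1 carbonyl back to an alkyne C1≡C14; the ring bond C1–C2 and the chain bond C13–C14. This leaves a C15 farnesyl chain (C2–C13 with Me18, Me19, Me20) and acetylene (C1, C14).
2. Forward: the chain first (farnesyl acetate → C13–OH → 11,12-oxide → C13–C14≡C1H → 3,4-oxide), then the 14-membered carbocycle by a Payne-relayed macrocyclising alkynylation (C1–C2), then the six-membered lactone on C3–OH and the C1 carbonyl (C15, C16, Me17 from a phosphonopropionate), last the hydroperoxide.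
3. Stereochemistry: C11/C12 and C4 from two Sharpless epoxidations with the same L-(+)-tartrate; C3 from the single SN2 inversion of the Payne step; C1 from hydride addition anti to the C3 substituent of the lactone; C15 by equilibration to the all-equatorial lactone; C8 from the suprafacial singlet-oxygen ene reaction on the ring alkene.
4. Enabling feature: C1 and C14 are the only adjacent carbons of the 14-membered ring that carry neither methyl nor oxygen, so they can be an alkyne. C2 is a CH2 flanked by C1 and by the anti C3–O/C4(Me)–OH pair, which is the product pattern of C1-opening of a Payne-rearranged geraniol-type 2,3-epoxy alcohol. An acetylide at C1 can therefore close the ring on C2 and at the same time set free C3–OH for the lactone O–C3–C2–C1–C15–C16.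

Key step: step 6

Remark (assumption): cembrane numbering of the target is used for all compounds (ring C1–C14; lactone branch C15(Me17)–C16 on C1; Me18, Me19, Me20 on C4, C8, C12). (2E,6E)-Farnesyl acetate, ethynyltrimethylsilane and 2-(diethoxyphosphoryl)propanoic acid are taken as purchasable.

**Route**

Step 1
Reactants: 1 (2E,6E)-farnesyl acetate
Product: 2 (2E,6E,10E)-12-hydroxyfarnesyl acetate (the new CH2OH is cembrane C13)
Conditions: SeO2 (cat.), t-BuOOH, salicylic acid (cat.), CH2Cl2, 0 °C → rt
Reagents that add atoms: tert-butyl hydroperoxide, CC(C)(C)OO (oxygen relayed by the SeO2 catalyst)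
Why: SeO2/t-BuOOH allylic oxidation (ene reaction then [2,3]-sigmatropic shift) should attack the (E)-methyl of the terminal, most electron-rich trisubstituted alkene, the C3 alkene being deactivated by the allylic acetate, and keeps the C11=C12 geometry.

Step 2
Reactants: 2 (2E,6E,10E)-12-hydroxyfarnesyl acetate
Product: 3 (2E,6E)-9-[(2S,3S)-3-(hydroxymethyl)-3-methyloxiran-2-yl]-3,7-dimethylnona-2,6-dien-1-yl acetate (11S,12S-oxide)
Conditions: Ti(OiPr)4 (cat.), L-(+)-diethyl tartrate (cat.), t-BuOOH, 4 Å MS, CH2Cl2, −20 °C
Reagents that add atoms: tert-butyl hydroperoxide, CC(C)(C)OO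
Why: Sharpless asymmetric epoxidation touches only the alkene that has a free allylic hydroxyl, and L-(+)-tartrate should deliver oxygen to the face of the (E)-2-methylalk-2-en-1-ol that gives the (11S,12S)-oxide.

Step 3
Reactants: 3 epoxy alcohol from step 2; 4 ethynyltrimethylsilane
Product: 6 (2E,6E)-3,7-dimethyl-9-[(2S,3S)-3-methyl-3-(3-trimethylsilylprop-2-yn-1-yl)oxiran-2-yl]nona-2,6-dien-1-yl acetate, via epoxy triflate 5 (not isolated)
Conditions: Tf2O, 2,6-lutidine, CH2Cl2, −78 °C; then LiC≡CSiMe3 (from 4, n-BuLi), THF/DMPU, −78 → −20 °C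
Reagents that add atoms: trifluoromethanesulfonic anhydride, O=S(=O)(OS(=O)(=O)C(F)(F)F)C(F)(F)F (its atoms stay only in 5); lithium (trimethylsilyl)acetylide from 4, [Li]C#C[Si](C)(C)C
Why: SN2 alkylation of a lithium acetylide by a primary oxiranylmethyl triflate, where direct displacement at C13 should outrun epoxide opening and attack on the acetate at low temperature (the tied-back oxirane carbon is less shielding than a true neopentyl centre); no stereocentre is touched.

Step 4
Reactants: 6 silylalkyne acetate from step 3
Product: 7 (2E,6E)-3,7-dimethyl-9-[(2S,3S)-3-methyl-3-(prop-2-yn-1-yl)oxiran-2-yl]nona-2,6-dien-1-ol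
Conditions: K2CO3 (cat.), MeOH, rt
Reagents that add atoms: none
Why: Methanolysis of the acetate and protodesilylation of the alkynylsilane should occur under the same mild base, which leaves the trisubstituted epoxide intact.

Step 5
Reactants: 7 enynol from step 4
Product: 8 {(2S,3S)-3-methyl-3-[(3E)-4-methyl-6-((2S,3S)-3-methyl-3-(prop-2-yn-1-yl)oxiran-2-yl)hex-3-en-1-yl]oxiran-2-yl}methanol (3S,4S,11S,12S)
Conditions: Ti(OiPr)4 (cat.), L-(+)-diethyl tartrate (cat.), t-BuOOH, 4 Å MS, CH2Cl2, −20 °C
Reagents that add atoms: tert-butyl hydroperoxide, CC(C)(C)OO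
Why: Second Sharpless asymmetric epoxidation, now of the geraniol-type allylic alcohol, for which the same L-(+)-tartrate should give the (3S,4S)-oxide under reagent control, while the central C7=C8 alkene, which has no allylic hydroxyl, stays for the last step.

Step 6
Reactants: 8 bis-epoxy alkynol from step 5
Product: 10 (3R,4S,7E,11S,12S)-11,12-epoxy-4,8,12-trimethylcyclotetradec-7-en-1(14)-yne-3,4-diol (cembrane numbering; triple bond C1≡C14), via Payne epoxide 9 (not isolated)
Conditions: n-BuLi (2.1 equiv), THF, −78 °C; then DMPU, dilute to 2 mM, −20 → 45 °C; H2O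
Reagents that add atoms: none
Why: Proposed new method: two equivalents of base give the C2 alkoxide and the C1 acetylide; the alkoxide equilibrates by Payne rearrangement (intramolecular SN2 at C3 with inversion) with the C2–C3 oxirane/C4 alkoxide isomer 9, and the acetylide opens the unhindered CH2 of this minor isomer, so that the equilibrium is drained (Curtin–Hammett) into the ring-closed dialkoxide. The closest known reaction types are the Payne rearrangement with C1 opening of 2,3-epoxy alcohols by thiolates, cyanide or sulfonium ylides, the opening of terminal epoxides by lithium acetylides in dipolar aprotic media, and the high-dilution cyclisation of acetylides that carry a remote electrophile to 14-membered cycloalkynes. The 14-membered ring closes in the 14-exo-tet mode by forming C1–C2, and the near-linear C14≡C1···C2 array of the transition state should be spanned without strain by the eleven remaining ring atoms. No new stereocentre arises: C4 keeps the oxygen delivered in step 5, C3 is inverted once by the Payne step to the 3R configuration of the target, and C11/C12 are not touched. The step needs attack at C2 in preference to C3, to the 11,12-oxide and to intermolecular reaction: C3 is shielded by the quaternary C4, C1 cannot reach the 11,12-oxide without closing a four- or five-membered ring across the linear alkyne, high dilution disfavours oligomers, and the base is limited to 2.1 equivalents so that the propargylic C13–H2 is not removed.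

Step 7
Reactants: 10 cycloalkyne diol from step 6
Product: 13 (3R,4S,7E,11S,12S)-11,12-epoxy-3,4-dihydroxy-4,8,12-trimethylcyclotetradec-7-en-1-one, via dimethylsilyl ether 11 (not isolated), via alkenyl oxasilolane 12 (not isolated)
Conditions: (HMe2Si)2NH, 60 °C; Karstedt Pt(0) catalyst, THF, rt; then 30% H2O2, KF, KHCO3, THF/MeOH, rt
Reagents that add atoms: 1,1,3,3-tetramethyldisilazane, C[SiH](C)N[SiH](C)C (silicon stays only in 11 and 12); hydrogen peroxide, OO
Why: Intramolecular hydrosilylation from the C3–O–SiHMe2 tether (Pt, syn, 5-exo-dig) should place silicon on C1 and hydrogen on C14 regiospecifically, and Tamao–Fleming oxidation of the alkenylsiloxane then unveils the C1 ketone without touching C3 (a silyl ether on the tertiary C4–OH would deliver silicon to C1 as well and is cleaved in the oxidative work-up).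

Step 8
Reactants: 13 hydroxy ketone from step 7; 14 2-(diethoxyphosphoryl)propanoic acid
Product: 15 3-O-[2-(diethoxyphosphoryl)propanoyl] ester of 13 (epimer mixture at the phosphonate carbon)
Conditions: DCC, DMAP (cat.), CH2Cl2, 0 °C → rt
Reagents that add atoms: 2-(diethoxyphosphoryl)propanoic acid 14, CC(C(=O)O)P(=O)(OCC)OCC
Why: Steglich esterification should acylate the secondary C3 hydroxyl while the tertiary C4 hydroxyl stays free; the new stereocentre at the phosphonate carbon is lost in the next step.

Step 9
Reactants: 15 keto phosphonate ester from step 8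
Product: 16 (3R,4S,7E,11S,12S)-11,12-epoxy-4-hydroxycembra-1(15),7-dien-16,3-olide
Conditions: LiCl, DBU, MeCN, rt
Reagents that add atoms: none
Why: Intramolecular Horner–Wadsworth–Emmons olefination under Masamune–Roush conditions should close the six-membered α-methyl-α,β-unsaturated δ-lactone by forming C15=C1, the phosphonate being far more acidic than the ketone α-CH2, which limits β-elimination of the acyloxy group.

Step 10
Reactants: 16 unsaturated lactone from step 9
Product: 18 (1R,3R,4S,7E,11S,12S,15S)-11,12-epoxy-4-hydroxycembr-7-en-16,3-olide, via 15-epi lactone 17 (not isolated)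
Conditions: NiCl2·6H2O (cat.), NaBH4, MeOH/THF, −20 → 0 °C; then DBU (cat.), CH2Cl2, rt
Reagents that add atoms: none
Why: Nickel boride conjugate reduction should deliver hydride to C1 on the face anti to the C3 substituent (as in the cis-4,6-selective reductions of 6-substituted 5,6-dihydropyran-2-ones), which sets 1R, and base equilibration of the epimerisable C15 should give the all-equatorial 15S lactone, while the isolated trisubstituted alkene and the epoxide are not reduced.

Step 11
Reactants: 18 Δ7 lactone from step 10
Product: 19 target, (1R,3R,4S,6E,8R,11S,12S,15S)-11,12-epoxy-8-hydroperoxy-4-hydroxycembr-6-en-16,3-olide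
Conditions: O2, visible light, tetraphenylporphyrin (cat.), CH2Cl2, −20 °C
Reagents that add atoms: dioxygen (as singlet oxygen), O=O
Why: Schenck ene reaction of singlet oxygen with the only alkene left: oxygen bonds to C8 and a hydrogen is taken suprafacially from C6 on the crowded (cis-effect) side of the E-alkene to give the 6E allylic hydroperoxide, the C8 configuration being set by attack on the outward-facing π-face of the ring alkene, which is expected to be the face leading to 8R; the regioisomer from C19–H abstraction is the foreseeable by-product.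

**Compound list**

1 | (2E,6E)-farnesyl acetate, (2E,6E)-3,7,11-trimethyldodeca-2,6,10-trien-1-yl acetate | CC(=O)OC/C=C(\C)CC/C=C(\C)CCC=C(C)C | starting material
2 | (2E,6E,10E)-12-hydroxy-3,7,11-trimethyldodeca-2,6,10-trien-1-yl acetate | CC(=O)OC/C=C(\C)CC/C=C(\C)CC/C=C(\C)CO | intermediate
3 | (2E,6E)-9-[(2S,3S)-3-(hydroxymethyl)-3-methyloxiran-2-yl]-3,7-dimethylnona-2,6-dien-1-yl acetate | CC(=O)OC/C=C(\C)CC/C=C(\C)CC[C@@H]1O[C@@]1(C)CO | intermediate
4 | ethynyltrimethylsilane | C#C[Si](C)(C)C | starting material
5 | trifluoromethanesulfonate of 3 at the oxiranylmethyl oxygen (C13) | CC(=O)OC/C=C(\C)CC/C=C(\C)CC[C@@H]1O[C@@]1(C)COS(=O)(=O)C(F)(F)F | intermediate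
6 | (2E,6E)-3,7-dimethyl-9-[(2S,3S)-3-methyl-3-(3-trimethylsilylprop-2-yn-1-yl)oxiran-2-yl]nona-2,6-dien-1-yl acetate | CC(=O)OC/C=C(\C)CC/C=C(\C)CC[C@@H]1O[C@@]1(C)CC#C[Si](C)(C)C | intermediate
7 | (2E,6E)-3,7-dimethyl-9-[(2S,3S)-3-methyl-3-(prop-2-yn-1-yl)oxiran-2-yl]nona-2,6-dien-1-ol | OC/C=C(\C)CC/C=C(\C)CC[C@@H]1O[C@@]1(C)CC#C | intermediate
8 | {(2S,3S)-3-methyl-3-[(3E)-4-methyl-6-((2S,3S)-3-methyl-3-(prop-2-yn-1-yl)oxiran-2-yl)hex-3-en-1-yl]oxiran-2-yl}methanol | OC[C@@H]1O[C@@]1(C)CC/C=C(\C)CC[C@@H]1O[C@@]1(C)CC#C | intermediate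
9 | Payne isomer of 8: (2S,5E)-6-methyl-8-[(2S,3S)-3-methyl-3-(prop-2-yn-1-yl)oxiran-2-yl]-2-[(2R)-oxiran-2-yl]oct-5-en-2-ol | C#CC[C@]1(C)O[C@H]1CC/C(C)=C/CC[C@](C)(O)[C@H]1CO1 | intermediate
10 | (3R,4S,7E,11S,12S)-11,12-epoxy-4,8,12-trimethylcyclotetradec-7-en-1(14)-yne-3,4-diol (cembrane numbering, C1≡C14) | C1#CC[C@]2(C)O[C@H]2CC/C(C)=C/CC[C@](C)(O)[C@H](O)C1 | intermediate
11 | 3-O-(dimethylsilyl) ether of 10 | C1#CC[C@]2(C)O[C@H]2CC/C(C)=C/CC[C@](C)(O[SiH](C)C)[C@H](O)C1 | intermediate
12 | 2,2-dimethyl-1-oxa-2-silacyclopentane spanning O(3)–C3–C2–C1 with silicon on C1 and a ring-cis C1=C14 alkene; 4-OH free, 11,12-oxide and Δ7 as in 10 | C[Si]1(C)O[C@@H]2C/C1=C\C[C@]3(C)O[C@H]3CC/C(C)=C/CC[C@]2(C)O | intermediate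
13 | (3R,4S,7E,11S,12S)-11,12-epoxy-3,4-dihydroxy-4,8,12-trimethylcyclotetradec-7-en-1-one | O=C1CC[C@]2(C)O[C@H]2CC/C(C)=C/CC[C@](C)(O)[C@H](O)C1 | intermediate
14 | 2-(diethoxyphosphoryl)propanoic acid | CC(C(=O)O)P(=O)(OCC)OCC | starting material
15 | 3-O-[2-(diethoxyphosphoryl)propanoyl] ester of 13 | O=C1CC[C@]2(C)O[C@H]2CC/C(C)=C/CC[C@](C)(O)[C@H](OC(=O)C(C)P(=O)(OCC)OCC)C1 | intermediate
16 | (3R,4S,7E,11S,12S)-11,12-epoxy-4-hydroxycembra-1(15),7-dien-16,3-olide | CC1=C2CC[C@]3(C)O[C@H]3CC/C(C)=C/CC[C@](C)(O)[C@@H](C2)OC1=O | intermediate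
17 | (1R,3R,4S,7E,11S,12S,15R)-11,12-epoxy-4-hydroxycembr-7-en-16,3-olide (15-epimer of 18) | C[C@H]1C(=O)O[C@@H]2C[C@H]1CC[C@]1(C)O[C@H]1CC/C(C)=C/CC[C@]2(C)O | intermediate
18 | (1R,3R,4S,7E,11S,12S,15S)-11,12-epoxy-4-hydroxycembr-7-en-16,3-olide | C[C@@H]1C(=O)O[C@@H]2C[C@H]1CC[C@]1(C)O[C@H]1CC/C(C)=C/CC[C@]2(C)O | intermediate
19 | (1R,3R,4S,6E,8R,11S,12S,15S)-11,12-epoxy-8-hydroperoxy-4-hydroxycembr-6-en-16,3-olide (CNP0297487.3) | C[C@@H]1C(=O)O[C@@H]2C[C@H]1CC[C@]1(C)O[C@H]1CC[C@@](C)(OO)/C=C/C[C@]2(C)O | target

Total step count: 11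
Longest linear sequence: 11 steps (1 → 19)

**Steps most likely to fail**

Step 6 (bears the label). The Payne isomer may be present in too small a proportion, and the lithium acetylide may open an unactivated oxirane too slowly at the dilution required, so that oligomerisation or base-induced decay of the dianion wins. The fallback sets out from 8 and comes back to the route at 10; it separates the rearrangement from the ring closure and uses a static, protected electrophile. Thiophenol and NaOH in aqueous t-BuOH should open the Payne-rearranged oxirane at C2 to give the phenylthio diol F1. S-Methylation with Me3O+ BF4− gives the sulfonium salt F2, which aqueous NaOH closes by attack of the C3 alkoxide on C2 to the isolated epoxy alcohol 9. Silylation of the tertiary hydroxyl (Me3SiCl, imidazole) gives the silyl ether F3, in which the oxirane can no longer revert. Ring closure of the lithium acetylide of F3 (n-BuLi, THF/HMPA, high dilution), an acetylide opening of a terminal epoxide, gives the macrocyclic silyl ether F4, and K2CO3 in MeOH returns 10.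

Step 11. The ring conformation may favour hydrogen abstraction from the C19 methyl group over C6, or oxygen attack on the wrong face, so that the exo-methylene secondary hydroperoxide or the 8-epimer dominates. The fallback sets out from 18 and comes back at 19; it replaces the pericyclic ene reaction by a radical hydroperoxidation whose position is fixed by where a hydrogen atom is added. The photo-oxygenation is run to completion and the 7-hydroperoxy-8(19)-ene regioisomer F5 is collected and reduced with PPh3 to the allylic alcohol F6. Burgess dehydration, which can only proceed towards C6, gives the (6E)-6,8(19)-diene F7. Isayama–Mukaiyama silylperoxidation (Co(II) β-diketonate, O2, Et3SiH) should add hydrogen to C19 and trap O2 at the tertiary terminus C8 of the allyl radical to give the triethylsilyl peroxide F8, and buffered fluoride (HF·pyridine) releases 19. The C8 configuration then depends on the face selectivity of oxygen capture in the ring, and the epimers may have to be separated.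

Step 9. Base-induced β-elimination of the acyloxy group from the β-acyloxy ketone (E1cB) may outrun the attack of the hindered phosphonate carbanion on the ring ketone. The fallback sets out from 13 and comes back at 16; it builds the same C15–C1 bond with a non-basic enolate and introduces the double bond afterwards. Acylation of 13 with 2-bromopropanoyl bromide and pyridine gives the bromo ester F9. SmI2 in THF at −78 °C (intramolecular Reformatsky reaction) closes the β-hydroxy δ-lactone F10. Dehydration with the Burgess reagent, followed by catalytic DBU to move the alkene into conjugation, gives 16.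

Further compounds
F1 | step 6 | phenylthio diol: C2–SPh, 3-OH and 4-OH configured as in 10, alkyne and 11,12-oxide as in 8 | C#CC[C@]1(C)O[C@H]1CC/C(C)=C/CC[C@](C)(O)[C@H](O)CSc1ccccc1
F2 | step 6 | S-methyl-S-phenylsulfonium tetrafluoroborate of F1 | C#CC[C@]1(C)O[C@H]1CC/C(C)=C/CC[C@](C)(O)[C@H](O)C[S+](C)c1ccccc1.F[B-](F)(F)F
F3 | step 6 | 4-O-trimethylsilyl ether of 9 | C#CC[C@]1(C)O[C@H]1CC/C(C)=C/CC[C@](C)(O[Si](C)(C)C)[C@H]1CO1
F4 | step 6 | 4-O-trimethylsilyl ether of 10 | C1#CC[C@]2(C)O[C@H]2CC/C(C)=C/CC[C@](C)(O[Si](C)(C)C)[C@H](O)C1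
F5 | step 11 | 7-hydroperoxy-8(19)-ene regioisomer of 19 (C7 configuration not defined) | C[C@@H]1C(=O)O[C@@H]2C[C@H]1CC[C@]1(C)O[C@H]1CCC(=C)C(OO)CC[C@]2(C)O
F6 | step 11 | 7-hydroxy-8(19)-ene lactone from F5 | C[C@@H]1C(=O)O[C@@H]2C[C@H]1CC[C@]1(C)O[C@H]1CCC(=C)C(O)CC[C@]2(C)O
F7 | step 11 | (6E)-6,8(19)-diene lactone | C[C@@H]1C(=O)O[C@@H]2C[C@H]1CC[C@]1(C)O[C@H]1CCC(=C)/C=C/C[C@]2(C)O
F8 | step 11 | triethylsilyl peroxide of 19 at C8 | C[C@@H]1C(=O)O[C@@H]2C[C@H]1CC[C@]1(C)O[C@H]1CC[C@@](C)(OO[Si](CC)(CC)CC)/C=C/C[C@]2(C)O
F9 | step 9 | 3-O-(2-bromopropanoyl) ester of 13 | O=C1CC[C@]2(C)O[C@H]2CC/C(C)=C/CC[C@](C)(O)[C@H](OC(=O)C(C)Br)C1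
F10 | step 9 | 1-hydroxy lactone: 16,3-olide with OH on C1 and H on C15 (C1 and C15 configurations not defined) | CC1C(=O)O[C@@H]2CC1(O)CC[C@]1(C)O[C@H]1CC/C(C)=C/CC[C@]2(C)O
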